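The route rests on reading cyclooctene ring B as a cyclobutanone enlarged by two alkyne carbons. The handle is the tetrasubstituted C(CH3)=C alkene shared by rings A and B, which lies next to the tertiary carbinol carbon of the B/C fusion: viewed as an enone, ring B is the four carbons of a cyclobutanone, its two alkenyl carbons and the two carbons of a tethered alkyne. A Rh(I)-catalysed [6+2] cycloisomerisation should cleave the acyl–C(alkenyl) bond and close rings A and B in one operation. Its precursor is an all-trans 2,3,4-trisubstituted cyclobutanone bearing ring D on one arm and an (E)-alkenyl chain ending in a methyl-capped alkyne on the other; ring C is closed last.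

Key step: step 21

Assumption: the sense of induction of the titanium TADDOLate in step 10 is assigned by analogy only; the (R,R)-ligand is written, and its antipode is used without other change if it delivers the opposite face.

Step 1
Reactants: 1 (S)-limonene
Product: 2 (S)-p-menth-1-ene [(4S)-1-methyl-4-(propan-2-yl)cyclohex-1-ene]
Conditions: H2 (1 atm, stopped after 1 equiv), PtO2 (cat.), EtOH, rt
Reagents that add atoms: none
Why: Catalytic hydrogenation reduces the unhindered 1,1-disubstituted isopropenyl alkene faster than the trisubstituted ring alkene, and the stereocentre is not involved.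

Step 2
Reactants: 2 (S)-p-menth-1-ene
Product: 4 (S)-6-oxo-3-(propan-2-yl)heptanal, via ozonide 3 (not isolated)
Conditions: O3, CH2Cl2, −78 °C; then Me2S, −78 °C → rt
Reagents that add atoms: ozone, [O-][O+]=O
Why: Ozonolysis with reductive work-up cleaves the only alkene to the 1,6-keto aldehyde; the stereocentre is β to the aldehyde and γ to the ketone and cannot enolise.

Step 3
Reactants: 4 (S)-6-oxo-3-(propan-2-yl)heptanal
Product: 5 (R)-2-methyl-5-(propan-2-yl)cyclopent-1-ene-1-carbaldehyde
Conditions: piperidine (cat.), AcOH (cat.), toluene, 80 °C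
Reagents that add atoms: none
Why: Amine-catalysed intramolecular aldol condensation closes ring D: the enamine of the aldehyde adds to the methyl ketone and dehydration gives the tetrasubstituted enal, while the isopropyl-bearing carbon is not acidic and keeps its configuration.

Step 4
Reactants: 5 (R)-2-methyl-5-(propan-2-yl)cyclopent-1-ene-1-carbaldehyde
Product: 6 [(R)-2-methyl-5-(propan-2-yl)cyclopent-1-en-1-yl]methanol
Conditions: NaBH4, CeCl3·7H2O, MeOH, 0 °C
Reagents that add atoms: none
Why: Luche reduction delivers hydride 1,2 to the enal and gives the allylic alcohol without touching the alkene.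

Step 5
Reactants: 6 [(R)-2-methyl-5-(propan-2-yl)cyclopent-1-en-1-yl]methanol
Product: 8 ethyl 2-[(1R,3R)-1-methyl-2-methylidene-3-(propan-2-yl)cyclopentyl]acetate, via ketene acetal 7 (not isolated)
Conditions: MeC(OEt)3 (excess), EtCO2H (cat.), 140 °C, EtOH distilled off
Reagents that add atoms: triethyl orthoacetate, CCOC(C)(OCC)OCC
Why: Johnson–Claisen rearrangement builds the quaternary carbon by a [3,3] shift of the ketene acetal formed in situ; the chair transition state is expected to lie over the ring face away from the neighbouring isopropyl group, so the acetate arm ends up anti to isopropyl and the methyl group syn to it.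

Step 6
Reactants: 8 ethyl 2-[(1R,3R)-1-methyl-2-methylidene-3-(propan-2-yl)cyclopentyl]acetate
Product: 10 ethyl 2-[(1R,2S,3R)-2-(hydroxymethyl)-1-methyl-3-(propan-2-yl)cyclopentyl]acetate, via alkylborane 9 (not isolated)
Conditions: 9-BBN, THF, 0 → 60 °C; then NaBO3·4H2O, THF/H2O, rt
Reagents that add atoms: sodium perborate, [Na+].[Na+].O[B-]1(O)OO[B-](O)(O)OO1 (oxygen); 9-borabicyclo[3.3.1]nonane, B1C2CCCC1CCC2 (boron, in 9 only)
Why: Anti-Markovnikov hydroboration–oxidation with a bulky borane that tolerates the ester; the borane should approach the exocyclic alkene from the face opposite both the isopropyl and the quaternary methyl group, so the new ring hydrogen is anti to isopropyl and the CH2OH arm is trans to the acetate arm (the later trans C/D fusion).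

Step 7
Reactants: 10 ethyl 2-[(1R,2S,3R)-2-(hydroxymethyl)-1-methyl-3-(propan-2-yl)cyclopentyl]acetate
Product: 11 ethyl 2-[(1R,2S,3R)-2-{[tert-butyl(dimethyl)silyl]oxymethyl}-1-methyl-3-(propan-2-yl)cyclopentyl]acetate
Conditions: TBSCl, imidazole, DMF, rt
Reagents that add atoms: tert-butyldimethylsilyl chloride, CC(C)(C)[Si](C)(C)Cl
Why: Standard silylation of a primary alcohol; it also prevents lactonisation onto the ester.

Step 8
Reactants: 11 ethyl 2-[(1R,2S,3R)-2-{[tert-butyl(dimethyl)silyl]oxymethyl}-1-methyl-3-(propan-2-yl)cyclopentyl]acetate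
Product: 12 2-[(1R,2S,3R)-2-{[tert-butyl(dimethyl)silyl]oxymethyl}-1-methyl-3-(propan-2-yl)cyclopentyl]acetaldehyde
Conditions: DIBAL-H (1.1 equiv), CH2Cl2, −78 °C; Rochelle salt work-up
Reagents that add atoms: none
Why: Partial reduction of the ester stops at the aldehyde because the tetrahedral aluminium hemiacetal of this hindered ester is stable at −78 °C.

Step 9
Reactants: 12 2-[(1R,2S,3R)-2-{[tert-butyl(dimethyl)silyl]oxymethyl}-1-methyl-3-(propan-2-yl)cyclopentyl]acetaldehyde, 13 2-(trimethylsilyl)-1,3-dithiane
Product: 15 2-{2-[(1R,2S,3R)-2-{[tert-butyl(dimethyl)silyl]oxymethyl}-1-methyl-3-(propan-2-yl)cyclopentyl]ethylidene}-1,3-dithiane (ketene dithioacetal), via lithiated silyl dithiane 14 (not isolated)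
Conditions: 13, n-BuLi, THF, −78 → 0 °C; then 12, −78 °C → rt
Reagents that add atoms: none
Why: Peterson olefination: the α-silyl carbanion adds to the aldehyde and loss of silanolate gives the ketene dithioacetal, whose dithiane carbon is the future carbinol carbon.

Step 10
Reactants: 15 ketene dithioacetal, 16 3-[(E)-but-2-enoyl]-1,3-oxazolidin-2-one
Product: 17 all-trans cyclobutane imide: 5,9-dithiaspiro[3.5]nonane bearing at C1 the (2-oxo-1,3-oxazolidin-3-yl)carbonyl group, at C2 methyl and at C3 the CH2 link to the ring D unit of 12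
Conditions: TiCl2(Oi-Pr)2, (R,R)-TADDOL, 4 Å MS, toluene–hexane, 0 °C
Reagents that add atoms: none
Why: Lewis acid-catalysed [2+2] cycloaddition of a ketene dithioacetal with an N-enoyl oxazolidinone (conjugate addition to the titanium-chelated imide, then closure of the titanium enolate on the dithio-stabilised cation): the chiral titanium diolate is expected to direct attack to the Si face of the β-carbon (ring B methyl carbon), the E geometry of 16 gives the trans methyl/acyl pair, and the third centre is expected trans to methyl as the less crowded arrangement (it is α to the later ketone and so correctable).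

Step 11
Reactants: 17 all-trans cyclobutane imide
Product: 18 all-trans cyclobutylmethanol (CH2OH in place of the imide of 17)
Conditions: LiBH4, THF, H2O (1 equiv), 0 °C
Reagents that add atoms: none
Why: Borohydride reduction of the N-acyl oxazolidinone gives the primary alcohol and releases the oxazolidinone; dithiane and silyl ether are inert.

Step 12
Reactants: 18 all-trans cyclobutylmethanol
Product: 19 all-trans cyclobutanecarbaldehyde (CHO in place of CH2OH of 18)
Conditions: SO3·pyridine, DMSO, i-Pr2NEt, CH2Cl2, 0 °C
Reagents that add atoms: none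
Why: Parikh–Doering oxidation is chosen because activated DMSO leaves the dithiane sulfur atoms alone; the α-centre already has the favoured trans arrangement.

Step 13
Reactants: 20 (R)-β-citronellene [(3R)-3,7-dimethylocta-1,6-diene]
Product: 22 (R)-4-methylhex-5-enal, via ozonide 21 (not isolated)
Conditions: O3 (1 equiv, Sudan Red 7B end-point), CH2Cl2, −78 °C; then Me2S
Reagents that add atoms: ozone, [O-][O+]=O
Why: The electron-rich trisubstituted alkene reacts with ozone much faster than the monosubstituted vinyl group, so a dye-indicated single equivalent cleaves it selectively.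

Step 14
Reactants: 22 (R)-4-methylhex-5-enal
Product: 23 (R)-1,1-dibromo-5-methylhepta-1,6-diene
Conditions: CBr4, PPh3, CH2Cl2, 0 °C
Reagents that add atoms: carbon tetrabromide, BrC(Br)(Br)Br
Why: First stage of the Corey–Fuchs homologation, a Wittig-type reaction of the dibromomethylene ylide with the aldehyde.

Step 15
Reactants: 23 (R)-1,1-dibromo-5-methylhepta-1,6-diene
Product: 25 (R)-3-methyloct-1-en-6-yne, via lithium acetylide 24 (not isolated)
Conditions: n-BuLi (2.1 equiv), THF, −78 → 0 °C; then MeI, −78 °C → rt
Reagents that add atoms: iodomethane, CI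
Why: Second stage of the Corey–Fuchs homologation: bromine–lithium exchange, Fritsch–Buttenberg–Wiechell rearrangement and deprotonation give the lithium acetylide, which is methylated.

Step 16
Reactants: 25 (R)-3-methyloct-1-en-6-yne
Product: 27 (R)-2-methylhept-5-yn-1-ol, via ozonide 26 (not isolated)
Conditions: O3 (Sudan Red 7B end-point), CH2Cl2, −78 °C; then NaBH4, MeOH, −78 °C → rt
Reagents that add atoms: ozone, [O-][O+]=O
Why: Alkenes are ozonised far faster than alkynes, so only the vinyl group is cleaved; borohydride reduces the ozonide straight to the alcohol, so no epimerisable α-branched aldehyde is exposed.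

Step 17
Reactants: 27 (R)-2-methylhept-5-yn-1-ol
Product: 28 5-{[(R)-2-methylhept-5-yn-1-yl]sulfanyl}-1-phenyl-1H-tetrazole
Conditions: 1-phenyl-1H-tetrazole-5-thiol, PPh3, DIAD, THF, 0 °C → rt
Reagents that add atoms: 1-phenyl-1H-tetrazole-5-thiol, Sc1nnnn1c1ccccc1
Why: Mitsunobu thioetherification of a primary alcohol by the acidic heteroaryl thiol.

Step 18
Reactants: 28 5-{[(R)-2-methylhept-5-yn-1-yl]sulfanyl}-1-phenyl-1H-tetrazole
Product: 29 5-{[(R)-2-methylhept-5-yn-1-yl]sulfonyl}-1-phenyl-1H-tetrazole
Conditions: (NH4)6Mo7O24·4H2O (cat.), 30% H2O2, EtOH, 0 °C → rt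
Reagents that add atoms: hydrogen peroxide, OO
Why: Molybdate-catalysed peroxide oxidation takes the sulfide to the sulfone; the isolated internal alkyne is inert.

Step 19
Reactants: 19 all-trans cyclobutanecarbaldehyde, 29 5-{[(R)-2-methylhept-5-yn-1-yl]sulfonyl}-1-phenyl-1H-tetrazole
Product: 31 masked enyne cyclobutane: 5,9-dithiaspiro[3.5]nonane bearing at C1 the (1E,3R)-3-methyloct-1-en-6-yn-1-yl chain, at C2 methyl and at C3 the CH2 link to ring D (all-trans), via potassium sulfonyl carbanion 30 (not isolated)
Conditions: 29, KHMDS, DME, −60 °C; then 19, −60 °C → rt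
Reagents that add atoms: none
Why: Julia–Kocienski olefination (addition, Smiles rearrangement, loss of SO2 and tetrazolone) should give the E-alkene with the phenyltetrazolyl sulfone, potassium counter-ion and DME; the E geometry matters because it is translated into a ring stereocentre in step 21.

Step 20
Reactants: 31 masked enyne cyclobutane
Product: 32 (all-trans) 2-[(1E,3R)-3-methyloct-1-en-6-yn-1-yl]-3-methyl-4-(ring D methyl)cyclobutan-1-one
Conditions: MeI, CaCO3, MeCN/H2O (9:1), 45 °C
Reagents that add atoms: water, O
Why: S-Methylation turns the dithiane into a leaving group and water hydrolyses the thionium ion under carbonate-buffered, near-neutral conditions that spare silyl ether, alkyne and alkene; the two α-centres are in the thermodynamically preferred all-trans arrangement, which is the one step 21 requires.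

Step 21
Reactants: 32 2-alkenylcyclobutanone with tethered alkyne
Product: 33 bicyclo[6.3.0]undecadienone (rings A and B): tetrasubstituted enone C(CH3)=C shared with cyclopentane A, cis-disubstituted ring B alkene, ring D unit on the CH2 arm α to the ketone
Conditions: [Rh(CO)2Cl]2 (5 mol %), toluene (0.02 M), 90 °C, Ar
Reagents that add atoms: none
Why: Proposed new method: Rh(I) is expected to couple the alkyne and the alkenyl group oxidatively, joining the inner alkyne carbon to the distal alkenyl carbon and leaving rhodium σ-bonded to the methyl-bearing alkyne carbon and to the alkenyl carbon attached to the four-membered ring; β-carbon elimination of the neighbouring acyl–C(α) bond (strained and allylic) then opens the cyclobutanone to a nine-membered acyl(alkenyl)rhodacycle with the alkene shifted into the ring, and C(acyl)–C(alkenyl) reductive elimination releases the enone and Rh(I). The closest known reaction types are the Rh(I)-catalysed intramolecular [6+2] cycloaddition of 2-vinylcyclobutanones with tethered alkenes and the [5+2] cycloaddition of vinylcyclopropanes with tethered alkynes; only the alkyne as two-carbon partner of a vinylcyclobutanone is new. Ring A closes in the cyclometallation as a 5-exo carbocyclisation over the three-carbon tether, and ring B closes in the reductive elimination by contraction of the nine-membered metallacycle, that is by two-carbon ring expansion of the cyclobutanone and not by end-to-end cyclisation. The single new stereocentre, the A/B fusion CH, is controlled by the alkenyl-bearing α-carbon of the cyclobutanone, whose configuration is relayed suprafacially across the allyl unit (E-alkene in, cis ring alkene out) before that carbon becomes sp2, and the ring A methyl centre reinforces the same face by sitting exo on the bicyclic rhodacycle, so the ring B carbon ends up trans to that methyl group; the geometry of the tetrasubstituted alkene follows from syn addition across the alkyne inside the ring. The step needs cleavage of the acyl–C(alkenyl) bond rather than the acyl–C(alkyl) bond or the other ring bond of the same carbon, and it needs ring opening to outrun β-hydride loss and decarbonylation: after cyclometallation rhodium sits β only to the alkenyl-bearing ring carbon, of whose two ring bonds the acyl one is weaker and leads to the stronger Rh–acyl bond, and the strain of the four-membered ring drives the opening.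

Step 22
Reactants: 33 bicyclo[6.3.0]undecadienone
Product: 34 enone silyl ether (33 with the disubstituted ring B alkene saturated)
Conditions: H2 (1 atm), RhCl(PPh3)3 (10 mol %), toluene, rt
Reagents that add atoms: none
Why: Homogeneous hydrogenation with the chlorotris(triphenylphosphine)rhodium catalyst reduces the cis-disubstituted alkene and leaves the tetrasubstituted conjugated alkene and the ketone alone; the flanking stereocentres are not touched.

Step 23
Reactants: 34 enone silyl ether
Product: 35 hydroxy enone (primary alcohol on the ring D arm)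
Conditions: HF·pyridine, pyridine, THF, 0 °C → rt
Reagents that add atoms: none
Why: Fluoride cleaves the primary silyl ether under buffered, non-basic conditions, which avoids γ-deprotonation of the enone.

Step 24
Reactants: 35 hydroxy enone
Product: 36 iodo enone (CH2I in place of CH2OH of 35)
Conditions: I2, PPh3, imidazole, CH2Cl2, 0 °C → rt
Reagents that add atoms: iodine, II
Why: Appel-type iodination: the alkoxyphosphonium ion of the primary alcohol is displaced by iodide in an SN2 step that involves no stereocentre.

Step 25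
Reactants: 36 iodo enone
Product: 38 target, via alkyllithium 37 (not isolated)
Conditions: t-BuLi (2.1 equiv), Et2O/pentane, −78 °C → rt; NH4Cl aq.
Reagents that add atoms: none
Why: Iodine–lithium exchange with t-BuLi is faster than attack of the reagent on the hindered ketone, and the primary alkyllithium then adds to the carbonyl in an intramolecular Barbier-type 6-exo closure of ring C; a chair transition state with the alkenyl carbon equatorial and the oxygen axial, on a ring whose bonds to rings B and D are already equatorial, should set the carbinol centre.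

Compound list
1 | (S)-limonene | CC1=CC[C@H](CC1)C(C)=C | starting material
2 | (S)-p-menth-1-ene | CC1=CC[C@H](CC1)C(C)C | intermediate
3 | ozonide of 2 | CC12OOC(O1)C[C@H](CC2)C(C)C | intermediate
4 | (S)-6-oxo-3-(propan-2-yl)heptanal | O=CC[C@H](CCC(C)=O)C(C)C | intermediate
5 | (R)-2-methyl-5-(propan-2-yl)cyclopent-1-ene-1-carbaldehyde | CC1=C(C=O)[C@@H](C(C)C)CC1 | intermediate
6 | [(R)-2-methyl-5-(propan-2-yl)cyclopent-1-en-1-yl]methanol | CC1=C(CO)[C@@H](C(C)C)CC1 | intermediate
7 | 1-ethoxyvinyl ether (ketene acetal) of 6 | C=C(OCC)OCC1=C(C)CC[C@@H]1C(C)C | intermediate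
8 | ethyl 2-[(1R,3R)-1-methyl-2-methylidene-3-(propan-2-yl)cyclopentyl]acetate | CCOC(=O)C[C@@]1(C)CC[C@H](C(C)C)C1=C | intermediate
9 | B-alkyl-9-borabicyclo[3.3.1]nonane from 8 | CCOC(=O)C[C@@]1(C)CC[C@H](C(C)C)[C@@H]1CB1C2CCCC1CCC2 | intermediate
10 | ethyl 2-[(1R,2S,3R)-2-(hydroxymethyl)-1-methyl-3-(propan-2-yl)cyclopentyl]acetate | CCOC(=O)C[C@@]1(C)CC[C@H](C(C)C)[C@@H]1CO | intermediate
11 | tert-butyldimethylsilyl ether of 10 | CCOC(=O)C[C@@]1(C)CC[C@H](C(C)C)[C@@H]1CO[Si](C)(C)C(C)(C)C | intermediate
12 | 2-[(1R,2S,3R)-2-{[tert-butyl(dimethyl)silyl]oxymethyl}-1-methyl-3-(propan-2-yl)cyclopentyl]acetaldehyde | O=CC[C@@]1(C)CC[C@H](C(C)C)[C@@H]1CO[Si](C)(C)C(C)(C)C | intermediate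
13 | 2-(trimethylsilyl)-1,3-dithiane | C[Si](C)(C)C1SCCCS1 | starting material
14 | 2-lithio-2-(trimethylsilyl)-1,3-dithiane | [Li]C1([Si](C)(C)C)SCCCS1 | intermediate
15 | ring D ketene dithioacetal (2-alkylidene-1,3-dithiane) | S1CCCSC1=CC[C@@]2(C)CC[C@H](C(C)C)[C@@H]2CO[Si](C)(C)C(C)(C)C | intermediate
16 | 3-[(E)-but-2-enoyl]-1,3-oxazolidin-2-one | C/C=C/C(=O)N1CCOC1=O | starting material
17 | all-trans cyclobutane imide, ketone masked as dithiane | O=C(N1CCOC1=O)[C@H]2[C@H](C)[C@@H](C[C@@]3(C)CC[C@H](C(C)C)[C@@H]3CO[Si](C)(C)C(C)(C)C)C24SCCCS4 | intermediate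
18 | all-trans cyclobutylmethanol | OC[C@H]1[C@H](C)[C@@H](C[C@@]2(C)CC[C@H](C(C)C)[C@@H]2CO[Si](C)(C)C(C)(C)C)C13SCCCS3 | intermediate
19 | all-trans cyclobutanecarbaldehyde | O=C[C@H]1[C@H](C)[C@@H](C[C@@]2(C)CC[C@H](C(C)C)[C@@H]2CO[Si](C)(C)C(C)(C)C)C13SCCCS3 | intermediate
20 | (R)-β-citronellene | CC(C)=CCC[C@@H](C)C=C | starting material
21 | ozonide of the trisubstituted alkene of 20 | CC1(C)OOC(O1)CC[C@@H](C)C=C | intermediate
22 | (R)-4-methylhex-5-enal | O=CCC[C@@H](C)C=C | intermediate
23 | (R)-1,1-dibromo-5-methylhepta-1,6-diene | BrC(Br)=CCC[C@@H](C)C=C | intermediate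
24 | [(5R)-5-methylhept-6-en-1-yn-1-yl]lithium | [Li]C#CCC[C@@H](C)C=C | intermediate
25 | (R)-3-methyloct-1-en-6-yne | CC#CCC[C@@H](C)C=C | intermediate
26 | ozonide of the vinyl group of 25 | CC#CCC[C@@H](C)C1OCOO1 | intermediate
27 | (R)-2-methylhept-5-yn-1-ol | CC#CCC[C@@H](C)CO | intermediate
28 | 5-{[(R)-2-methylhept-5-yn-1-yl]sulfanyl}-1-phenyl-1H-tetrazole | CC#CCC[C@@H](C)CSc1nnnn1c1ccccc1 | intermediate
29 | 5-{[(R)-2-methylhept-5-yn-1-yl]sulfonyl}-1-phenyl-1H-tetrazole | CC#CCC[C@@H](C)CS(=O)(=O)c1nnnn1c1ccccc1 | intermediate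
30 | potassium α-sulfonyl carbanion of 29 | CC#CCC[C@@H](C)[CH-]S(=O)(=O)c1nnnn1c1ccccc1.[K+] | intermediate
31 | masked enyne cyclobutane (dithiane, E-alkene, all-trans) | CC#CCC[C@@H](C)/C=C/[C@H]1[C@H](C)[C@@H](C[C@@]2(C)CC[C@H](C(C)C)[C@@H]2CO[Si](C)(C)C(C)(C)C)C13SCCCS3 | intermediate
32 | all-trans 2-alkenylcyclobutanone with tethered alkyne | CC#CCC[C@@H](C)/C=C/[C@H]1[C@H](C)[C@@H](C[C@@]2(C)CC[C@H](C(C)C)[C@@H]2CO[Si](C)(C)C(C)(C)C)C1=O | intermediate
33 | bicyclo[6.3.0]undecadienone carrying ring D | C/C1=C2\CC[C@@H](C)[C@@H]2/C=C\[C@H](C)[C@@H](C[C@@]3(C)CC[C@H](C(C)C)[C@@H]3CO[Si](C)(C)C(C)(C)C)C1=O | intermediate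
34 | enone silyl ether | C/C1=C2\CC[C@@H](C)[C@@H]2CC[C@H](C)[C@@H](C[C@@]3(C)CC[C@H](C(C)C)[C@@H]3CO[Si](C)(C)C(C)(C)C)C1=O | intermediate
35 | hydroxy enone | C/C1=C2\CC[C@@H](C)[C@@H]2CC[C@H](C)[C@@H](C[C@@]3(C)CC[C@H](C(C)C)[C@@H]3CO)C1=O | intermediate
36 | iodo enone | C/C1=C2\CC[C@@H](C)[C@@H]2CC[C@H](C)[C@@H](C[C@@]3(C)CC[C@H](C(C)C)[C@@H]3CI)C1=O | intermediate
37 | alkyllithium from 36 | C/C1=C2\CC[C@@H](C)[C@@H]2CC[C@H](C)[C@@H](C[C@@]3(C)CC[C@H](C(C)C)[C@@H]3C[Li])C1=O | intermediate
38 | target | C/C1=C2\CC[C@@H](C)[C@@H]2CC[C@H](C)[C@H]2C[C@@]3(C)CC[C@H](C(C)C)[C@@H]3C[C@]12O | target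

Total step count: 25. Longest linear sequence: 19 steps (steps 1–12, then 19–25); the sulfone branch (steps 13–18) is 6 steps.

Steps most likely to fail

1. Step 21 (proposed new method). The alkyne may not enter the cycle productively: decarbonylation of an acyl-rhodium species, β-hydride loss from the rhodacyclopentene (plain enyne cycloisomerisation) or a thermal 1,3-acyl shift of the vinylcyclobutanone could consume the substrate before ring expansion. The fallback uses known chemistry. The two-carbon partner is changed to a terminal alkene, the substrate class for which the Rh(I) [6+2] reaction of 2-vinylcyclobutanones is established, and the methyl-bearing enone is built afterwards. It sets out from dibromo-olefin 23 and aldehyde 19 and comes back at enone 34.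
   - Sulfone: n-BuLi and a proton quench convert 23 into (R)-3-methylhept-1-en-6-yne F1. Ozonolysis of the vinyl group with NaBH4 work-up gives (R)-2-methylhex-5-yn-1-ol F2, and semi-hydrogenation (H2, Pd/CaCO3–Pb, quinoline) gives (R)-2-methylhex-5-en-1-ol F3. Mitsunobu reaction with 1-phenyltetrazole-5-thiol gives sulfide F4, and molybdate/H2O2 oxidation gives sulfone F5.
   - Cyclobutanone: Julia–Kocienski olefination of 19 with F5 gives the diene dithiane F6, which is hydrolysed (MeI, CaCO3) to the alkenylcyclobutanone with tethered terminal alkene F7.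
   - Ring expansion and enone: [Rh(CO)2Cl]2 in toluene at 110 °C should give the cis-fused bicyclic ketone F8, with the same relay of configuration to the A/B fusion carbon. Hydrogenation (H2, Pd/C) gives the saturated ketone F9. Methylenation at its only α-CH2 (paraformaldehyde, N-methylanilinium trifluoroacetate, THF, reflux) gives the α-methylene ketone F10. Isomerisation of the exocyclic alkene into the ring-fusion position (RhCl3·3H2O, EtOH, 70 °C) gives 34.

2. Step 10. Conjugate addition of the trisubstituted ketene dithioacetal to the β-methyl acceptor may be slow, so that hydrolysis of the ketene dithioacetal, an open-chain Michael adduct that does not close, or an uncatalysed background path erode yield and facial control. The fallback replaces the acceptor by the more electrophilic fumarate-derived imide, the benchmark substrate class of this cycloaddition, and generates the ring B methyl group from the extra ester. It sets out from ketene dithioacetal 15 and comes back at dithiane 31.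
   - Cycloaddition with methyl (E)-4-oxo-4-(2-oxo-1,3-oxazolidin-3-yl)but-2-enoate F11 (made in one step from methyl hydrogen fumarate) under the conditions of step 10 gives the all-trans cyclobutane ester imide F12.
   - NaBH4 in THF/H2O reduces only the imide to give hydroxy ester F13, and Parikh–Doering oxidation gives aldehyde F14.
   - Julia–Kocienski olefination with 29 gives enyne ester F15.
   - DIBAL-H gives primary alcohol F16, mesylation (MsCl, Et3N) gives mesylate F17, and LiEt3BH displaces the mesylate by hydride to give 31.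

3. Step 25. The alkyllithium may be quenched by proton transfer from the α- or γ-positions of the enone, t-BuLi may attack the carbonyl directly, or closure may occur on the wrong carbonyl face. The fallback replaces the strongly basic organolithium by a nitronate, a soft carbanion that closes ring C reversibly under mild base, so the carbinol configuration comes under thermodynamic control; the nitro group is then removed. It sets out from iodide 36 and comes back at 38.
   - AgNO2 in Et2O gives nitro enone F18.
   - Catalytic DBU in MeCN gives the β-nitro alcohol F19 by intramolecular Henry reaction.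
   - Bu3SnH/AIBN in toluene at 110 °C removes the secondary nitro group to give 38.

Further compounds
F1 | step 21 | (R)-3-methylhept-1-en-6-yne | C#CCC[C@@H](C)C=C
F2 | step 21 | (R)-2-methylhex-5-yn-1-ol | C#CCC[C@@H](C)CO
F3 | step 21 | (R)-2-methylhex-5-en-1-ol | C=CCC[C@@H](C)CO
F4 | step 21 | 5-{[(R)-2-methylhex-5-en-1-yl]sulfanyl}-1-phenyl-1H-tetrazole | C=CCC[C@@H](C)CSc1nnnn1c1ccccc1
F5 | step 21 | 5-{[(R)-2-methylhex-5-en-1-yl]sulfonyl}-1-phenyl-1H-tetrazole | C=CCC[C@@H](C)CS(=O)(=O)c1nnnn1c1ccccc1
F6 | step 21 | diene dithiane (analogue of 31 with terminal alkene) | C=CCC[C@@H](C)/C=C/[C@H]1[C@H](C)[C@@H](C[C@@]2(C)CC[C@H](C(C)C)[C@@H]2CO[Si](C)(C)C(C)(C)C)C13SCCCS3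
F7 | step 21 | all-trans 2-alkenylcyclobutanone with tethered terminal alkene | C=CCC[C@@H](C)/C=C/[C@H]1[C@H](C)[C@@H](C[C@@]2(C)CC[C@H](C(C)C)[C@@H]2CO[Si](C)(C)C(C)(C)C)C1=O
F8 | step 21 | cis-fused bicyclo[6.3.0]undecenone | O=C1C[C@@H]2CC[C@@H](C)[C@@H]2/C=C\[C@H](C)[C@H]1C[C@@]3(C)CC[C@H](C(C)C)[C@@H]3CO[Si](C)(C)C(C)(C)C
F9 | step 21 | saturated cis-fused bicyclo[6.3.0]undecanone | O=C1C[C@@H]2CC[C@@H](C)[C@@H]2CC[C@H](C)[C@H]1C[C@@]3(C)CC[C@H](C(C)C)[C@@H]3CO[Si](C)(C)C(C)(C)C
F10 | step 21 | α-methylene ketone | O=C1C(=C)[C@@H]2CC[C@@H](C)[C@@H]2CC[C@H](C)[C@H]1C[C@@]3(C)CC[C@H](C(C)C)[C@@H]3CO[Si](C)(C)C(C)(C)C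
F11 | step 10 | methyl (E)-4-oxo-4-(2-oxo-1,3-oxazolidin-3-yl)but-2-enoate | COC(=O)/C=C/C(=O)N1CCOC1=O
F12 | step 10 | all-trans cyclobutane ester imide | O=C(N1CCOC1=O)[C@H]2[C@H](C(=O)OC)[C@@H](C[C@@]3(C)CC[C@H](C(C)C)[C@@H]3CO[Si](C)(C)C(C)(C)C)C24SCCCS4
F13 | step 10 | hydroxy ester | OC[C@H]1[C@H](C(=O)OC)[C@@H](C[C@@]2(C)CC[C@H](C(C)C)[C@@H]2CO[Si](C)(C)C(C)(C)C)C13SCCCS3
F14 | step 10 | aldehyde ester | O=C[C@H]1[C@H](C(=O)OC)[C@@H](C[C@@]2(C)CC[C@H](C(C)C)[C@@H]2CO[Si](C)(C)C(C)(C)C)C13SCCCS3
F15 | step 10 | enyne ester | CC#CCC[C@@H](C)/C=C/[C@H]1[C@H](C(=O)OC)[C@@H](C[C@@]2(C)CC[C@H](C(C)C)[C@@H]2CO[Si](C)(C)C(C)(C)C)C13SCCCS3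
F16 | step 10 | enyne primary alcohol | CC#CCC[C@@H](C)/C=C/[C@H]1[C@H](CO)[C@@H](C[C@@]2(C)CC[C@H](C(C)C)[C@@H]2CO[Si](C)(C)C(C)(C)C)C13SCCCS3
F17 | step 10 | enyne mesylate | CC#CCC[C@@H](C)/C=C/[C@H]1[C@H](COS(C)(=O)=O)[C@@H](C[C@@]2(C)CC[C@H](C(C)C)[C@@H]2CO[Si](C)(C)C(C)(C)C)C13SCCCS3
F18 | step 25 | nitro enone | C/C1=C2\CC[C@@H](C)[C@@H]2CC[C@H](C)[C@@H](C[C@@]3(C)CC[C@H](C(C)C)[C@@H]3C[N+](=O)[O-])C1=O
F19 | step 25 | β-nitro alcohol (nitro-bearing carbon as a mixture) | C/C1=C2\CC[C@@H](C)[C@@H]2CC[C@H](C)[C@H]2C[C@@]3(C)CC[C@H](C(C)C)[C@@H]3C([N+](=O)[O-])[C@]12O
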